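## The problem

The target (15) is an indane. Five-membered ring B (C1, C2, C3, C3a, C7a) is fused to resorcinol ring A (hydroxyls on C4 and C6). C1 carries the 4-hydroxybenzoyl group (C8 carbonyl, ring D), C2 carries the 4-hydroxyphenyl ring C, and C3 carries the 3,5-dihydroxyphenyl ring E. The three contiguous stereocentres are all (R) and all cis, so the aroyl group and two aryl rings crowd one face of ring B.

C1 is benzylic and α to the C8 ketone. It epimerises under acid or base, and the all-cis arrangement is expected to be the less stable one at this centre. C1 therefore has to be set kinetically and late, with nothing harsh afterwards.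

C2 and C3 are configurationally stable. Their cis relation can come from syn addition of hydrogen to a C2=C3 double bond, and once fixed they can control C1 through protonation of a C1 enolate on the face they leave open. None of these relays supplies absolute configuration; a catalyst has to bring it in.

Six phenols must be carried in protected form and released without strong Lewis acid or base. The feature that makes the plan possible is that C1 is α to the C8 carbonyl. It can carry a temporary hydroxyl as a tertiary ketol that cannot epimerise. That carbinol can be made by adding a C2 alkenyl-metal to the C1 ketone of a C1/C8 diketone, it directs hydrogen to C2=C3, and it can be removed reductively through the enolate whose protonation sets C1.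

## Retrosynthesis

**Phenol release (15 from 14).** The last cut is at the six O–C bonds of the protecting groups. Methyl ethers are rejected. Used last, BBr3 would equilibrate the all-cis ketone through its boron enolate; used before deoxygenation, it would expose a tertiary benzylic ketol to ionisation and α-ketol rearrangement. Benzyl ethers fall to hydrogenolysis at neutral pH, so the precursor is the hexa-O-benzyl derivative (14) of the target. The forward step must remove six benzyl groups without touching the C8 carbonyl or C1–H.

**C1–H from C1–OH (14 from 12).** C1–H is traced back to a C1–O bond in ketol 12. Making C1–H directly by alkylation or equilibration would leave the most labile centre to thermodynamic control, which favours the wrong epimer. Ketol 12 is no simpler in skeleton, but its C1 is quaternary and cannot epimerise. The forward reaction must cleave C1–O through the C1=C8 samarium enolate 13 and protonate it on the face opposite rings C and E.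

**C2–H and C3–H (12 from 11).** Both hydrogens are removed to give indenol 11 with a C2=C3 double bond. Syn addition of hydrogen fixes the cis relation of rings C and E in one operation, where two separate C–C bond formations would each need their own control. The precursor has one stereocentre instead of three. The forward step must deliver hydrogen on the hydroxyl face only. Because C1 is later rewritten from C2 and C3, material hydrogenated on the aroyl face would end as the enantiomer of 14, so 12 must be purified as a single diastereomer.

**Ring B (11 from 9 and 10).** The key cut removes the C3–ring E bond and the C1–C2 bond. Indenol 11 opens to the achiral alkynyl 1,2-diketone 9 and boronic acid 10. Cutting C1–C8 instead (acyl anion plus indenone) closes no ring and offers no obvious catalyst for C1. Cutting C3–C3a and C1–C7a would require ring A to be attached twice. The chosen cut closes ring B, brings in the fourth arene and creates the quaternary carbinol in one catalytic, enantioselective operation. The diketone it needs already holds the C8 carbonyl of the target. The forward reaction must put nickel on C2 and ring E on C3, choose the C1 over the C8 carbonyl, and select one face of the C1 ketone.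

**The diketone (9 from 8, 7, then 4 and 5).** C8=O is traced to a methylene (ketone 8), C1=O to a carbinol (alcohol 7), and the C1–C8 bond to addition of benzylic Grignard reagent 6 (from chloride 5) to aldehyde 4. Oxidising a second alkyne to the diketone is ruled out because it could not be told apart from C2≡C3. Each forward step need only leave the diaryl alkyne untouched.

**Alkyne and arene (4 from 2 and 3; 2 from 1).** C3a–C3 is a Sonogashira bond between bromide 2 and alkyne 3. Bromide 2 comes from aldehyde 1 by bromination ortho to the formyl group. The four building blocks 1, 3, 5 and 10 are commercial benzyl ethers.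

## Roads not taken

**Alternative 1:** The cut removes rings E and C from C3 and C2 at once, leaving indene A1, which already holds C1 and a C8 carbinol. Forward, Ni(cod)2 with hydroxide in an alcohol solvent would add aryl iodide A2 (ring E) and arylboronic acid A3 (ring C) across C2=C3 on the face of the C8 alkoxide. The sequence is oxidative addition, alkoxide-guided syn insertion that puts nickel on C2 in a five-membered chelate, transmetallation and reductive elimination, giving the all-cis alcohol A4.
- Merits: two aryl–carbon bonds and two stereocentres form in one convergent step. The syn mechanism and the tether secure the all-cis relation. No tetrasubstituted alkene has to be hydrogenated, and the aryl groups can be varied late.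
- Weak points: no ring closes, and the burden moves to A1, which must be one enantiomer at C1. Its C1–H is allylic and benzylic, so under hydroxide the double bond can shift into the conjugated position and erase the only centre everything depends on. β-Hydride loss from the C2–nickel species competes. A4 must still be oxidised at C8 and deprotected with the fragile all-cis C1–H already in place.
- Comparison: this road is more convergent, and its relative stereocontrol is mechanistically surer than hydrogenation of a crowded alkene. The chosen plan sets against it that absolute configuration is created catalytically from an achiral precursor in the ring-forming step, and that C1 stays quaternary until the step before last.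

**Alternative 2:** The cut runs through ring A (C3a–C4 and C7–C7a). The resorcinol is built last on cyclopentanone A5, which carries the aroyl group and rings C and E. Forward, the dianion of A5 (LDA) would be acylated at C3a by ketal ester A6 (Claisen). Mild acid and acetate buffer would then free the C6 ketone, let the C7 methyl add to the C7a carbonyl and aromatise, giving A7 with ring A as a free 4,6-diol.
- Merits: polyketide-like logic, no transition metal, ring A arrives unprotected, and the stereocentres are set on a simple carbocycle.
- Weak points: C1 lies between two carbonyls in A5 and next to one in A7 throughout a basic and then acidic sequence, so A7 emerges as the C1 epimer with the aroyl group trans to ring C. Correcting it needs a contra-thermodynamic protonation, and the BBr3 cleavage of four methyl ethers that follows would equilibrate C1 again. Site selectivity of the dianion acylation and the absolute configuration of A5 are further open points.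
- Comparison: this road is better on raw-material cost and avoids both the regiochemical question of the nickel step and the hydrogenation. The chosen plan sets against it that C1 is held as a carbinol until a single kinetic, near-neutral event, which is what the all-cis isomer requires.

**Alternative 3:** The cut is at C1–C7a and C3–C3a, the two bonds from ring A to the benzylic carbons. CsF in MeCN would release aryne A9 from silyl triflate A8. 1,3-Diketone A10 would insert the aryne into its α-carbon–carbonyl bond (enolate carbon adds meta to the 3-methoxy group, the aryl anion closes onto the carbonyl, the four-membered ring fragments) to give keto ketone A11.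
- Merits: one mild step joins rings A, D and E with C8, C1 and C3 from two simple achiral partners. The acyl-alkylation of arynes is well established and the methoxy group steers its regiochemistry.
- Weak points: A11 has no ring B, no C2, no ring C and no stereocentre. The unsymmetrical diketone A10 can transfer either acyl group. A carbon bearing ring C still has to be inserted between C1 and C3, and three stereocentres including the labile C1 must then be set with no built-in source of absolute configuration.
- Comparison: its key step is shorter and more certain to work than the nickel cyclisation, and it is the faster way to assemble carbon. The chosen plan sets against it that its key step closes ring B and creates the stereocentre from which the other three follow.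

Key step: step 6

Assumption: the sense of induction of the phosphinooxazoline ligand on this substrate class cannot be predicted with certainty; the Ph-PHOX enantiomer that gives the (1R) carbinol is chosen by trial.

## Route

Step 1
Reactants: 1 3,5-bis(benzyloxy)benzaldehyde
Product: 2 2-bromo-3,5-bis(benzyloxy)benzaldehyde
Conditions: NBS (1.05 equiv), MeCN, 0 °C → rt
Reagents that add atoms: N-bromosuccinimide, O=C1CCC(=O)N1Br
Why: Electrophilic aromatic bromination; the position ortho to the formyl group and para to one ether is the established site for 3,5-dialkoxybenzaldehydes, the position between the two ethers being more hindered. Polar, initiator-free conditions avoid benzylic bromination.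

Step 2
Reactants: 2 2-bromo-3,5-bis(benzyloxy)benzaldehyde; 3 1-(benzyloxy)-4-ethynylbenzene
Product: 4 3,5-bis(benzyloxy)-2-{[4-(benzyloxy)phenyl]ethynyl}benzaldehyde
Conditions: PdCl2(PPh3)2 (5 mol %), CuI (10 mol %), Et3N, DMF, 70 °C
Reagents that add atoms: none
Why: Sonogashira coupling; the ortho formyl group activates the hindered aryl bromide towards oxidative addition, and this coupling is standard for 2-bromo-3,5-dialkoxybenzaldehydes.

Step 3
Reactants: 4 3,5-bis(benzyloxy)-2-{[4-(benzyloxy)phenyl]ethynyl}benzaldehyde; 5 4-(benzyloxy)benzyl chloride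
Product: 7 racemic 1-[3,5-bis(benzyloxy)-2-{[4-(benzyloxy)phenyl]ethynyl}phenyl]-2-[4-(benzyloxy)phenyl]ethan-1-ol, via Grignard reagent 6 (not isolated)
Conditions: 5, Mg, 2-MeTHF, 0 °C; then 4, THF, −78 → 0 °C; aq NH4Cl
Reagents that add atoms: none
Why: Grignard addition to an aldehyde forms the C1–C8 bond; 2-MeTHF and slow addition at 0 °C limit Wurtz coupling of the benzylic halide. The diaryl alkyne is inert to the reagent, and the new stereocentre is lost in step 4.

Step 4
Reactants: 7 racemic 1-[3,5-bis(benzyloxy)-2-{[4-(benzyloxy)phenyl]ethynyl}phenyl]-2-[4-(benzyloxy)phenyl]ethan-1-ol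
Product: 8 1-[3,5-bis(benzyloxy)-2-{[4-(benzyloxy)phenyl]ethynyl}phenyl]-2-[4-(benzyloxy)phenyl]ethan-1-one
Conditions: Dess–Martin periodinane, CH2Cl2, 0 °C → rt
Reagents that add atoms: none
Why: Dess–Martin oxidation of a secondary benzylic alcohol; neutral and metal-free, so the ortho alkynyl ketone is not induced to cyclise.

Step 5
Reactants: 8 1-[3,5-bis(benzyloxy)-2-{[4-(benzyloxy)phenyl]ethynyl}phenyl]-2-[4-(benzyloxy)phenyl]ethan-1-one
Product: 9 1-[3,5-bis(benzyloxy)-2-{[4-(benzyloxy)phenyl]ethynyl}phenyl]-2-[4-(benzyloxy)phenyl]ethane-1,2-dione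
Conditions: SeO2 (1.5 equiv), 1,4-dioxane/H2O (20:1), 100 °C
Reagents that add atoms: selenium dioxide, O=[Se]=O
Why: Riley oxidation of a deoxybenzoin methylene to the benzil through the enol; without strong acid SeO2 leaves diaryl alkynes alone.

Step 6
Reactants: 9 1-[3,5-bis(benzyloxy)-2-{[4-(benzyloxy)phenyl]ethynyl}phenyl]-2-[4-(benzyloxy)phenyl]ethane-1,2-dione; 10 3,5-bis(benzyloxy)phenylboronic acid
Product: 11 [(1R)-4,6-bis(benzyloxy)-3-[3,5-bis(benzyloxy)phenyl]-2-[4-(benzyloxy)phenyl]-1-hydroxy-1H-inden-1-yl][4-(benzyloxy)phenyl]methanone
Conditions: Ni(OAc)2·4H2O (10 mol %), Ph-PHOX [2-(2-diphenylphosphinophenyl)-4-phenyl-4,5-dihydrooxazole] (10 mol %, the enantiomer that delivers the (1R) carbinol), 10 (2 equiv), MeCN/2-MeTHF (3:2), 80 °C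
Reagents that add atoms: none
Why: Proposed new method: the closest known reaction type is the nickel-catalysed enantioselective anti-carbometallative cyclisation of alkyne-tethered ketones with arylboronic acids (Ni(OAc)2, phosphinooxazoline ligand), established for aryl–alkyl alkynes but not for a diaryl alkyne joined through an arene to a 1,2-diketone. Transmetallation of 10 gives a ring E–nickel species (divalent nickel throughout, no redox change) that adds syn across C3≡C2, ring E to C3 and nickel to C2. The resulting E-alkenylnickel, with nickel trans to ring A, isomerises reversibly to the Z isomer through a carbene-like zwitterion, stabilised by donor ring C on the nickel-bearing carbon and by rings A and E on the carbanionic carbon. Only the Z isomer reaches the C1 carbonyl; 1,2-insertion of C1=O into the C2–Ni bond closes ring B in the 5-exo-trig mode at the carbonyl carbon, and protonolysis of the nickel alkoxide by water or acetic acid releases 11 and the catalyst. C1 is the only new stereocentre and is set under ligand control, the oxazoline substituent selecting the face of the C1 ketone that the alkenyl carbon attacks. The step needs nickel on C2: the P,N-ligated metal is the bulkier partner in the four-centre insertion and should avoid C3, which is flanked by the 2,6-disubstituted ring A, whereas ring E has free ortho positions; insertion the other way closes no ring and would appear as hydroarylated alkyne. It also needs attack on C1 and not C8: C1 is nearer (five- against six-membered closure) and is not deactivated by a para-alkoxy donor as the C8 carbonyl is.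

Step 7
Reactants: 11 [(1R)-4,6-bis(benzyloxy)-3-[3,5-bis(benzyloxy)phenyl]-2-[4-(benzyloxy)phenyl]-1-hydroxy-1H-inden-1-yl][4-(benzyloxy)phenyl]methanone
Product: 12 [(1S,2S,3R)-4,6-bis(benzyloxy)-3-[3,5-bis(benzyloxy)phenyl]-2-[4-(benzyloxy)phenyl]-1-hydroxy-2,3-dihydro-1H-inden-1-yl][4-(benzyloxy)phenyl]methanone (hydroxyl, H-2 and H-3 on one face; the changed descriptors at C1 and C2 follow from the sequence rule only)
Conditions: [Ir(cod)(PCy3)(py)]PF6 (10 mol %), H2 (50 bar), CH2Cl2, rt
Reagents that add atoms: none
Why: Hydroxyl-directed homogeneous hydrogenation: the cationic iridium binds the tertiary allylic C1 hydroxyl and delivers both hydrogens syn to C2 and C3 on the hydroxyl face, so rings C and E end cis to each other and to the aroyl group. That face is also the less hindered one, and this catalyst cleaves neither benzyl ethers nor the C1–O bond.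

Step 8
Reactants: 12 [(1S,2S,3R)-4,6-bis(benzyloxy)-3-[3,5-bis(benzyloxy)phenyl]-2-[4-(benzyloxy)phenyl]-1-hydroxy-2,3-dihydro-1H-inden-1-yl][4-(benzyloxy)phenyl]methanone
Product: 14 [(1R,2R,3R)-4,6-bis(benzyloxy)-3-[3,5-bis(benzyloxy)phenyl]-2-[4-(benzyloxy)phenyl]-2,3-dihydro-1H-inden-1-yl][4-(benzyloxy)phenyl]methanone, via samarium enolate 13 (not isolated)
Conditions: SmI2 (2.5 equiv), THF/MeOH, −78 °C; pH 7 phosphate buffer at −78 °C
Reagents that add atoms: none
Why: SmI2 reduction of an α-hydroxy ketone: electron transfer to the aryl ketone gives a ketyl that expels the C1 oxygen, and a second electron gives enolate 13. Methanol protonates C1 on the face opposite rings C and E (kinetic ketonisation of an exocyclic enolate from its open face), placing the aroyl group cis to both; the cold buffered quench prevents equilibration.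

Step 9
Reactants: 14 [(1R,2R,3R)-4,6-bis(benzyloxy)-3-[3,5-bis(benzyloxy)phenyl]-2-[4-(benzyloxy)phenyl]-2,3-dihydro-1H-inden-1-yl][4-(benzyloxy)phenyl]methanone
Product: 15 [(1R,2R,3R)-3-(3,5-dihydroxyphenyl)-4,6-dihydroxy-2-(4-hydroxyphenyl)-2,3-dihydro-1H-inden-1-yl](4-hydroxyphenyl)methanone
Conditions: H2 (1 atm), Pd/C (10 % Pd), EtOAc/MeOH, rt
Reagents that add atoms: none
Why: Hydrogenolysis of six aryl benzyl ethers under neutral conditions, chosen because C1–H of the all-cis ketone would not survive acidic or basic deprotection. The 4-hydroxybenzoyl carbonyl is a deactivated, vinylogous acid-type ketone and should outlast the benzyl ethers if the reaction is stopped at full debenzylation.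

## Compound list

1 | 3,5-bis(benzyloxy)benzaldehyde | O=Cc1cc(OCc2ccccc2)cc(OCc2ccccc2)c1 | starting material
2 | 2-bromo-3,5-bis(benzyloxy)benzaldehyde | O=Cc1cc(OCc2ccccc2)cc(OCc2ccccc2)c1Br | intermediate
3 | 1-(benzyloxy)-4-ethynylbenzene | C#Cc1ccc(OCc2ccccc2)cc1 | starting material
4 | 3,5-bis(benzyloxy)-2-{[4-(benzyloxy)phenyl]ethynyl}benzaldehyde | O=Cc1cc(OCc2ccccc2)cc(OCc2ccccc2)c1C#Cc1ccc(OCc2ccccc2)cc1 | intermediate
5 | 4-(benzyloxy)benzyl chloride | ClCc1ccc(OCc2ccccc2)cc1 | starting material
6 | [4-(benzyloxy)benzyl]magnesium chloride | Cl[Mg]Cc1ccc(OCc2ccccc2)cc1 | intermediate (not isolated)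
7 | racemic 1-[3,5-bis(benzyloxy)-2-{[4-(benzyloxy)phenyl]ethynyl}phenyl]-2-[4-(benzyloxy)phenyl]ethan-1-ol | OC(Cc1ccc(OCc2ccccc2)cc1)c1cc(OCc2ccccc2)cc(OCc2ccccc2)c1C#Cc1ccc(OCc2ccccc2)cc1 | intermediate
8 | 1-[3,5-bis(benzyloxy)-2-{[4-(benzyloxy)phenyl]ethynyl}phenyl]-2-[4-(benzyloxy)phenyl]ethan-1-one | O=C(Cc1ccc(OCc2ccccc2)cc1)c1cc(OCc2ccccc2)cc(OCc2ccccc2)c1C#Cc1ccc(OCc2ccccc2)cc1 | intermediate
9 | 1-[3,5-bis(benzyloxy)-2-{[4-(benzyloxy)phenyl]ethynyl}phenyl]-2-[4-(benzyloxy)phenyl]ethane-1,2-dione | O=C(C(=O)c1ccc(OCc2ccccc2)cc1)c1cc(OCc2ccccc2)cc(OCc2ccccc2)c1C#Cc1ccc(OCc2ccccc2)cc1 | intermediate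
10 | 3,5-bis(benzyloxy)phenylboronic acid | OB(O)c1cc(OCc2ccccc2)cc(OCc2ccccc2)c1 | starting material
11 | [(1R)-4,6-bis(benzyloxy)-3-[3,5-bis(benzyloxy)phenyl]-2-[4-(benzyloxy)phenyl]-1-hydroxy-1H-inden-1-yl][4-(benzyloxy)phenyl]methanone | O=C(c1ccc(OCc2ccccc2)cc1)[C@@]1(O)c2cc(OCc3ccccc3)cc(OCc3ccccc3)c2C(c2cc(OCc3ccccc3)cc(OCc3ccccc3)c2)=C1c1ccc(OCc2ccccc2)cc1 | intermediate
12 | [(1S,2S,3R)-4,6-bis(benzyloxy)-3-[3,5-bis(benzyloxy)phenyl]-2-[4-(benzyloxy)phenyl]-1-hydroxy-2,3-dihydro-1H-inden-1-yl][4-(benzyloxy)phenyl]methanone | O=C(c1ccc(OCc2ccccc2)cc1)[C@@]1(O)c2cc(OCc3ccccc3)cc(OCc3ccccc3)c2[C@@H](c2cc(OCc3ccccc3)cc(OCc3ccccc3)c2)[C@H]1c1ccc(OCc2ccccc2)cc1 | intermediate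
13 | samarium enolate of 14 (C1=C8 enolate, O–SmI2; C2 and C3 as in 12) | I[Sm](I)OC(c1ccc(OCc2ccccc2)cc1)=C1c2cc(OCc3ccccc3)cc(OCc3ccccc3)c2[C@@H](c2cc(OCc3ccccc3)cc(OCc3ccccc3)c2)[C@H]1c1ccc(OCc2ccccc2)cc1 | intermediate (not isolated)
14 | [(1R,2R,3R)-4,6-bis(benzyloxy)-3-[3,5-bis(benzyloxy)phenyl]-2-[4-(benzyloxy)phenyl]-2,3-dihydro-1H-inden-1-yl][4-(benzyloxy)phenyl]methanone | O=C(c1ccc(OCc2ccccc2)cc1)[C@H]1c2cc(OCc3ccccc3)cc(OCc3ccccc3)c2[C@@H](c2cc(OCc3ccccc3)cc(OCc3ccccc3)c2)[C@H]1c1ccc(OCc2ccccc2)cc1 | intermediate
15 | [(1R,2R,3R)-3-(3,5-dihydroxyphenyl)-4,6-dihydroxy-2-(4-hydroxyphenyl)-2,3-dihydro-1H-inden-1-yl](4-hydroxyphenyl)methanone | O=C(c1ccc(O)cc1)[C@H]1c2cc(O)cc(O)c2[C@@H](c2cc(O)cc(O)c2)[C@H]1c1ccc(O)cc1 | target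

## Step count and least certain steps

Total: 9 steps. Longest linear sequence: 9 steps (1 to 15); compounds 3, 5 and 10 enter as purchased.

**Step 6 (key step).** The most likely failure is aryl–nickel insertion with the opposite regiochemistry (nickel on C3), which cannot cyclise and drains 9 into hydroarylation. Closure onto the C8 carbonyl, direct aryl addition to the diketone and poor face selectivity at C1 are further risks. The fallback uses only established reactions, sets out from bromoaldehyde 2 and returns at 11.
- Palladium-catalysed annulation of 2 (Larock indenone synthesis: Pd(OAc)2, NaOAc, n-Bu4NCl, DMF, 100 °C) with {[3,5-bis(benzyloxy)phenyl]ethynyl}trimethylsilane F1 places silicon next to the carbonyl. F1 is prepared by Sonogashira coupling of commercial 1-bromo-3,5-bis(benzyloxy)benzene with ethynyltrimethylsilane. The product is 4,6-bis(benzyloxy)-3-[3,5-bis(benzyloxy)phenyl]-2-(trimethylsilyl)-1H-inden-1-one F2.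
- ICl exchanges silicon for iodine to give the 2-iodoindenone F3. Suzuki coupling with commercial 4-(benzyloxy)phenylboronic acid then gives the 2,3-diarylindenone F4, in which the positions of rings C and E are fixed by construction.
- The aroyl carbon is added as an acyl anion equivalent. 2-[4-(Benzyloxy)phenyl]-1,3-dithiane F5 (from 4-(benzyloxy)benzaldehyde and propane-1,3-dithiol) is lithiated with n-BuLi in THF at −78 °C to the 2-lithio-1,3-dithiane F6. This adds 1,2 to the C1 carbonyl of F4 to give the tertiary carbinol dithiane F7.
- Hydrolysis of the dithioacetal (MeI, CaCO3, aqueous MeCN) gives the racemic ketol F8. Preparative chromatography on a chiral stationary phase separates 11 from its enantiomer F9.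
- The price is that catalytic asymmetric induction is replaced by resolution.

**Step 7.** The process to fear is failure of the cationic iridium to turn over on a triaryl-substituted tetrasubstituted alkene, or partial delivery from the ketone-bound face; the latter would surface after step 8 as loss of enantiomeric purity. The fallback sets out from 11 and returns at 15. Hydrogenation over Pd/C (H2, EtOAc/MeOH) would saturate C2=C3 from the less hindered hydroxyl face by steric approach control on the surface instead of coordination to a soluble cation. It would cleave the six benzyl ethers in the same operation, giving the hexaphenol ketol F10. SmI2 in THF/MeOH then removes the C1 hydroxyl of F10 and gives 15, so C1 is created in the last operation. Hydrogenolysis of the allylic C1–O bond is the process to watch there.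

**Step 8.** Three processes threaten it: reduction of the chelated ketyl to a diol instead of C–O cleavage, poor facial selectivity in the protonation, and equilibration of C1 by samarium alkoxides before the quench. The fallback sets out from 12 and returns at 15. Dehydration with Burgess reagent (syn elimination; H-2 is cis to the hydroxyl and is the only β-hydrogen) gives the C1=C2 enone F11 with C3 intact. Hydrogenation over Pd/C adds hydrogen to C1=C2 from the face opposite ring E, which places the aroyl group and ring C cis to ring E, and removes the benzyl groups in the same operation. C1 is then set by syn hydrogenation instead of enolate protonation.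

**Step 5.** Oxidation at the alkyne, or acid-induced cyclisation of the ortho alkynyl ketone, may compete with oxidation of the methylene. The fallback sets out from 2 and returns at 9 by building the diketone before the alkyne exists. Grignard reagent 6 adds to 2 to give the bromo alcohol F12. Dess–Martin oxidation gives the bromo ketone F13 and SeO2 the bromo diketone F14. Sonogashira coupling of F14 with 3, the bromide now activated by the ortho diketone, gives 9.

**Step 9.** Over-reduction of the C8 carbonyl, or incomplete debenzylation if the reaction is stopped early, are the likely failures. The fallback sets out from 14 and returns at 15 without new intermediates. BCl3 with pentamethylbenzene as benzyl cation scavenger in CH2Cl2 at −78 °C cleaves aryl benzyl ethers by a Lewis acid pathway that cannot reduce the ketone. It is kept cold and short and quenched with MeOH at −78 °C to spare C1.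

## Further compounds

F1 | step 6 | {[3,5-bis(benzyloxy)phenyl]ethynyl}trimethylsilane | C[Si](C)(C)C#Cc1cc(OCc2ccccc2)cc(OCc2ccccc2)c1
F2 | step 6 | 4,6-bis(benzyloxy)-3-[3,5-bis(benzyloxy)phenyl]-2-(trimethylsilyl)-1H-inden-1-one | C[Si](C)(C)C1=C(c2cc(OCc3ccccc3)cc(OCc3ccccc3)c2)c2c(OCc3ccccc3)cc(OCc3ccccc3)cc2C1=O
F3 | step 6 | 4,6-bis(benzyloxy)-3-[3,5-bis(benzyloxy)phenyl]-2-iodo-1H-inden-1-one | IC1=C(c2cc(OCc3ccccc3)cc(OCc3ccccc3)c2)c2c(OCc3ccccc3)cc(OCc3ccccc3)cc2C1=O
F4 | step 6 | 4,6-bis(benzyloxy)-3-[3,5-bis(benzyloxy)phenyl]-2-[4-(benzyloxy)phenyl]-1H-inden-1-one | O=C1C(c2ccc(OCc3ccccc3)cc2)=C(c2cc(OCc3ccccc3)cc(OCc3ccccc3)c2)c2c(OCc3ccccc3)cc(OCc3ccccc3)cc12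
F5 | step 6 | 2-[4-(benzyloxy)phenyl]-1,3-dithiane | C1CSC(SC1)c1ccc(OCc2ccccc2)cc1
F6 | step 6 | 2-lithio-2-[4-(benzyloxy)phenyl]-1,3-dithiane | [Li]C1(SCCCS1)c1ccc(OCc2ccccc2)cc1
F7 | step 6 | racemic 4,6-bis(benzyloxy)-3-[3,5-bis(benzyloxy)phenyl]-2-[4-(benzyloxy)phenyl]-1-{2-[4-(benzyloxy)phenyl]-1,3-dithian-2-yl}-1H-inden-1-ol | OC1(C2(SCCCS2)c2ccc(OCc3ccccc3)cc2)c2cc(OCc3ccccc3)cc(OCc3ccccc3)c2C(c2cc(OCc3ccccc3)cc(OCc3ccccc3)c2)=C1c1ccc(OCc2ccccc2)cc1
F8 | step 6 | racemic 11 | O=C(c1ccc(OCc2ccccc2)cc1)C1(O)c2cc(OCc3ccccc3)cc(OCc3ccccc3)c2C(c2cc(OCc3ccccc3)cc(OCc3ccccc3)c2)=C1c1ccc(OCc2ccccc2)cc1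
F9 | step 6 | (1S) enantiomer of 11 | O=C(c1ccc(OCc2ccccc2)cc1)[C@]1(O)c2cc(OCc3ccccc3)cc(OCc3ccccc3)c2C(c2cc(OCc3ccccc3)cc(OCc3ccccc3)c2)=C1c1ccc(OCc2ccccc2)cc1
F10 | step 7 | [(1S,2S,3R)-3-(3,5-dihydroxyphenyl)-1,4,6-trihydroxy-2-(4-hydroxyphenyl)-2,3-dihydro-1H-inden-1-yl](4-hydroxyphenyl)methanone | O=C(c1ccc(O)cc1)[C@@]1(O)c2cc(O)cc(O)c2[C@@H](c2cc(O)cc(O)c2)[C@H]1c1ccc(O)cc1
F11 | step 8 | [(1S)-5,7-bis(benzyloxy)-1-[3,5-bis(benzyloxy)phenyl]-2-[4-(benzyloxy)phenyl]-1H-inden-3-yl][4-(benzyloxy)phenyl]methanone (indene numbering; the C1=C2 enone of the route numbering with C3 unchanged) | O=C(c1ccc(OCc2ccccc2)cc1)C1=C(c2ccc(OCc3ccccc3)cc2)[C@H](c2cc(OCc3ccccc3)cc(OCc3ccccc3)c2)c2c(OCc3ccccc3)cc(OCc3ccccc3)cc12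
F12 | step 5 | racemic 1-[2-bromo-3,5-bis(benzyloxy)phenyl]-2-[4-(benzyloxy)phenyl]ethan-1-ol | OC(Cc1ccc(OCc2ccccc2)cc1)c1cc(OCc2ccccc2)cc(OCc2ccccc2)c1Br
F13 | step 5 | 1-[2-bromo-3,5-bis(benzyloxy)phenyl]-2-[4-(benzyloxy)phenyl]ethan-1-one | O=C(Cc1ccc(OCc2ccccc2)cc1)c1cc(OCc2ccccc2)cc(OCc2ccccc2)c1Br
F14 | step 5 | 1-[2-bromo-3,5-bis(benzyloxy)phenyl]-2-[4-(benzyloxy)phenyl]ethane-1,2-dione | O=C(C(=O)c1ccc(OCc2ccccc2)cc1)c1cc(OCc2ccccc2)cc(OCc2ccccc2)c1Br
F0 | step 9 | none | none
A1 | alternative 1 | [4-(benzyloxy)phenyl][4,6-bis(benzyloxy)-1H-inden-1-yl]methanol, C1 configured as in 15, C8 either epimer | OC(c1ccc(OCc2ccccc2)cc1)[C@@H]1C=Cc2c(OCc3ccccc3)cc(OCc3ccccc3)cc21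
A2 | alternative 1 | 1-iodo-3,5-bis(benzyloxy)benzene | Ic1cc(OCc2ccccc2)cc(OCc2ccccc2)c1
A3 | alternative 1 | 4-(benzyloxy)phenylboronic acid | OB(O)c1ccc(OCc2ccccc2)cc1
A4 | alternative 1 | all-cis 1-{[4-(benzyloxy)phenyl](hydroxy)methyl}-2-[4-(benzyloxy)phenyl]-3-[3,5-bis(benzyloxy)phenyl]-4,6-bis(benzyloxy)indane | OC(c1ccc(OCc2ccccc2)cc1)[C@H]1c2cc(OCc3ccccc3)cc(OCc3ccccc3)c2[C@@H](c2cc(OCc3ccccc3)cc(OCc3ccccc3)c2)[C@H]1c1ccc(OCc2ccccc2)cc1
A5 | alternative 2 | 4-(3,5-dimethoxyphenyl)-2-(4-methoxybenzoyl)-3-(4-methoxyphenyl)cyclopentan-1-one, aryl groups cis, C2 of the cyclopentanone enolisable | O=C(c1ccc(OC)cc1)C1C(=O)C[C@@H](c2cc(OC)cc(OC)c2)[C@H]1c1ccc(OC)cc1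
A6 | alternative 2 | methyl (2-methyl-1,3-dioxolan-2-yl)acetate | COC(=O)CC1(C)OCCO1
A7 | alternative 2 | tetramethyl ether of the C1 epimer of the target (ring A as free 4,6-diol) | O=C(c1ccc(OC)cc1)[C@@H]1c2cc(O)cc(O)c2[C@@H](c2cc(OC)cc(OC)c2)[C@H]1c1ccc(OC)cc1
A8 | alternative 3 | 3,5-dimethoxy-2-(trimethylsilyl)phenyl trifluoromethanesulfonate | COc1cc(OC)c([Si](C)(C)C)c(OS(=O)(=O)C(F)(F)F)c1
A9 | alternative 3 | 3,5-dimethoxybenzyne | COC1=CC(OC)=CC#C1
A10 | alternative 3 | 1-(3,5-dimethoxyphenyl)-3-(4-methoxyphenyl)propane-1,3-dione | COc1ccc(cc1)C(=O)CC(=O)c1cc(OC)cc(OC)c1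
A11 | alternative 3 | 2-[2-(3,5-dimethoxybenzoyl)-3,5-dimethoxyphenyl]-1-(4-methoxyphenyl)ethanone | COc1ccc(cc1)C(=O)Cc1cc(OC)cc(OC)c1C(=O)c1cc(OC)cc(OC)c1
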